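**Retrosynthetic overview**
1. Target 19 ⇐ the ester C–O bond, made last by Mitsunobu coupling of vanillic acid 17 with the trans dienol 16, with inversion at C1.
2. 16 ⇐ trienol 15 (isopropenyl → isopropyl); 15 ⇐ enantioselective transannular [2,3]-Wittig ring contraction of the 13-membered diallyl ether 12, which sets C1 and C10.
3. 12 ⇐ ring closure through a C–O bond: intramolecular Williamson etherification of hydroxy chloride 10.
4. 10 ⇐ (2Z,6Z)-farnesol 7 (chlorination, terminal SeO2 oxidation); 7 ⇐ neryl chloride 3 + dilithiated prenol (Z-selective C5 homologation).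
5. Ring order: 13-membered oxacycle first (step 5), then the 10-membered carbocycle by contraction (step 6).

Assumption: the SMILES is read literally, so both ring olefins are Z and the ester oxygen and isopropyl group are cis on the ring (1R,10S); the sense of induction of the (S,S)-ligand in step 6 is assumed, and the equally available (R,R)-ligand is used if the first run shows the opposite sense.

**Step 1**
Reactants: 1 nerol
Product: 3 neryl chloride, via neryl mesylate 2 (not isolated)
Conditions: MsCl, LiCl, 2,4,6-collidine, DMF, 0 °C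
Reagents that add atoms: lithium chloride, [Li+].[Cl-]
Why: Mesylation followed by in situ SN2 displacement by chloride under buffered, non-ionising conditions converts the primary allylic alcohol into the chloride without allylic transposition or loss of the Z geometry.

**Step 2**
Reactants: 3 neryl chloride; 4 prenol
Product: 7 (2Z,6Z)-farnesol, via dilithiated prenol 5 (not isolated), via lithium (2Z,6Z)-farnesolate 6 (not isolated)
Conditions: 4 (1.3 equiv), n-BuLi (2.0 equiv per 4), TMEDA, Et2O/hexane, 0 °C → rt, 20 h; then 3, THF, −78 → 0 °C; H2O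
Reagents that add atoms: none
Why: Alkoxide-directed allylic lithiation removes a proton from the methyl group cis to CH2OLi, and the chelated Z allyl anion is alkylated at its CH2 terminus by the primary allylic chloride (dianion alkylation, SN2), so the new trisubstituted olefin is formed Z.

**Step 3**
Reactants: 7 (2Z,6Z)-farnesol
Product: 9 (2Z,6Z)-farnesyl chloride, via (2Z,6Z)-farnesyl mesylate 8 (not isolated)
Conditions: MsCl, LiCl, 2,4,6-collidine, DMF, 0 °C
Reagents that add atoms: lithium chloride, [Li+].[Cl-]
Why: The same mesylate/chloride SN2 sequence as in step 1 gives the primary allylic chloride with both Z olefins intact.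

**Step 4**
Reactants: 9 (2Z,6Z)-farnesyl chloride
Product: 10 (2E,6Z,10Z)-12-chloro-2,6,10-trimethyldodeca-2,6,10-trien-1-ol
Conditions: SeO2 (0.3 equiv), t-BuOOH (3 equiv), salicylic acid (0.1 equiv), CH2Cl2, 0 °C → rt
Reagents that add atoms: tert-butyl hydroperoxide, CC(C)(C)OO
Why: Catalytic SeO2 allylic oxidation (ene reaction, then [2,3]-sigmatropic shift) attacks the most accessible and electron-rich olefin, the terminal isopropylidene group far from CH2Cl, and oxidises its E methyl group, so the new allylic alcohol is E.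

**Step 5**
Reactants: 10 hydroxy chloride
Product: 12 (3E,7Z,11Z)-3,7,11-trimethyl-1-oxacyclotrideca-3,7,11-triene, via sodium alkoxide 11 (not isolated)
Conditions: NaH (3 equiv), THF, 60 °C, syringe-pump addition of 10 over 12 h (final 3 mM)
Reagents that add atoms: none
Why: Intramolecular Williamson etherification under high dilution closes the 13-membered ring by SN2 attack of the primary alkoxide on the primary allylic chloride, a ring closure known for the related all-E hydroxy chloride, and it creates no stereocenter and leaves the olefin geometries untouched.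

**Step 6**
Reactants: 12 cyclic ether
Product: 15 (1R,2Z,6Z,10S)-3,7-dimethyl-10-(prop-1-en-2-yl)cyclodeca-2,6-dien-1-ol, via 13-lithio ether 13 (not isolated), via lithium alkoxide 14 (not isolated)
Conditions: t-BuLi (1.5 equiv), (S,S)-2,2'-(pentane-3,3-diyl)bis(4-isopropyl-4,5-dihydrooxazole) (1.6 equiv), hexane/Et2O 10:1, −78 °C, 6 h; H2O
Reagents that add atoms: none
Why: Proposed new method: an enantioselective transannular [2,3]-Wittig ring contraction of an unactivated bis-allylic macrocyclic ether under external chiral-ligand control, in which the t-BuLi–bis(oxazoline) complex removes one of the two enantiotopic protons at C13 (the OCH2 next to the unsubstituted vinylic CH, less hindered than C2 beside the methyl-bearing C3), the α-oxy allyllithium 13 rearranges at −78 °C faster than it epimerises through the five-membered envelope transition state (C13 bonds to C4 with inversion at the lithiated carbon while O1–C2 breaks), and the E geometry of the migrating C3=C4 unit gives the anti product, which on the new ten-membered ring places OH and isopropenyl trans, so one event forms the carbocycle and fixes both stereocenters as (1R,10S); closest known chemistry is the racemic base-induced [2,3]-Wittig contraction of 13-membered diallyl ethers, its chiral lithium amide variant on allyl propargyl macrocycles, and the alkyllithium/bis(oxazoline)-mediated enantioselective [2,3]-Wittig rearrangement of acyclic allyl ethers.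

**Step 7**
Reactants: 15 trienol
Product: 16 (1S,2Z,6Z,10S)-3,7-dimethyl-10-(propan-2-yl)cyclodeca-2,6-dien-1-ol
Conditions: H2 (1 atm), RhCl(PPh3)3 (5 mol %), toluene, rt
Reagents that add atoms: none
Why: Homogeneous hydrogenation with RhCl(PPh3)3 reduces the unhindered 1,1-disubstituted isopropenyl olefin much faster than the two trisubstituted ring olefins, and no stereocenter is formed or touched (the C1 descriptor changes from R to S only through CIP priorities).

**Step 8**
Reactants: 16 trans dienol; 17 vanillic acid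
Product: 19 (1R,2Z,6Z,10S)-3,7-dimethyl-10-(propan-2-yl)cyclodeca-2,6-dien-1-yl 4-hydroxy-3-methoxybenzoate, via alkoxyphosphonium vanillate 18 (not isolated)
Conditions: 17 (2 equiv), PPh3, DIAD, toluene/THF, 0 °C → rt
Reagents that add atoms: none
Why: Mitsunobu esterification, in which the carboxylic acid (pKa about 4.5) is the pronucleophile while the far less acidic phenol is not engaged, and the carboxylate displaces the oxyphosphonium group of the secondary allylic alcohol by SN2 with inversion, turning (1S) into (1R) and placing the ester oxygen cis to the isopropyl group.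

**Compound list**
1 | nerol, (2Z)-3,7-dimethylocta-2,6-dien-1-ol | OC/C=C(/C)CCC=C(C)C | starting material
2 | neryl mesylate, (2Z)-3,7-dimethylocta-2,6-dien-1-yl methanesulfonate | CS(=O)(=O)OC/C=C(/C)CCC=C(C)C | intermediate
3 | neryl chloride, (2Z)-1-chloro-3,7-dimethylocta-2,6-diene | ClC/C=C(/C)CCC=C(C)C | intermediate
4 | prenol, 3-methylbut-2-en-1-ol | CC(C)=CCO | starting material
5 | dilithiated prenol, lithium (2Z)-4-lithio-3-methylbut-2-en-1-olate | [Li]OC/C=C(/C)C[Li] | intermediate
6 | lithium (2Z,6Z)-farnesolate, lithium (2Z,6Z)-3,7,11-trimethyldodeca-2,6,10-trien-1-olate | [Li]OC/C=C(/C)CC/C=C(/C)CCC=C(C)C | intermediate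
7 | (2Z,6Z)-farnesol, (2Z,6Z)-3,7,11-trimethyldodeca-2,6,10-trien-1-ol | OC/C=C(/C)CC/C=C(/C)CCC=C(C)C | intermediate
8 | (2Z,6Z)-farnesyl mesylate | CS(=O)(=O)OC/C=C(/C)CC/C=C(/C)CCC=C(C)C | intermediate
9 | (2Z,6Z)-farnesyl chloride, (2Z,6Z)-1-chloro-3,7,11-trimethyldodeca-2,6,10-triene | ClC/C=C(/C)CC/C=C(/C)CCC=C(C)C | intermediate
10 | (2E,6Z,10Z)-12-chloro-2,6,10-trimethyldodeca-2,6,10-trien-1-ol | ClC/C=C(/C)CC/C=C(/C)CC/C=C(\C)CO | intermediate
11 | sodium (2E,6Z,10Z)-12-chloro-2,6,10-trimethyldodeca-2,6,10-trien-1-olate | ClC/C=C(/C)CC/C=C(/C)CC/C=C(\C)C[O-].[Na+] | intermediate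
12 | (3E,7Z,11Z)-3,7,11-trimethyl-1-oxacyclotrideca-3,7,11-triene | O1C/C=C(/C)CC/C=C(/C)CC/C=C(\C)C1 | intermediate
13 | 13-lithio-(3E,7Z,11Z)-3,7,11-trimethyl-1-oxacyclotrideca-3,7,11-triene (configuration at C13 not fixed) | O1C([Li])/C=C(/C)CC/C=C(/C)CC/C=C(\C)C1 | intermediate
14 | lithium (1R,2Z,6Z,10S)-3,7-dimethyl-10-(prop-1-en-2-yl)cyclodeca-2,6-dien-1-olate | [Li]O[C@@H]1/C=C(/C)CC/C=C(/C)CC[C@H]1C(C)=C | intermediate
15 | (1R,2Z,6Z,10S)-3,7-dimethyl-10-(prop-1-en-2-yl)cyclodeca-2,6-dien-1-ol (OH and isopropenyl trans) | O[C@@H]1/C=C(/C)CC/C=C(/C)CC[C@H]1C(C)=C | intermediate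
16 | (1S,2Z,6Z,10S)-3,7-dimethyl-10-(propan-2-yl)cyclodeca-2,6-dien-1-ol (OH and isopropyl trans) | O[C@@H]1/C=C(/C)CC/C=C(/C)CC[C@H]1C(C)C | intermediate
17 | vanillic acid, 4-hydroxy-3-methoxybenzoic acid | COc1cc(C(=O)O)ccc1O | starting material
18 | {[(1S,2Z,6Z,10S)-3,7-dimethyl-10-(propan-2-yl)cyclodeca-2,6-dien-1-yl]oxy}(triphenyl)phosphonium 4-hydroxy-3-methoxybenzoate | O([P+](c2ccccc2)(c2ccccc2)c2ccccc2)[C@@H]1/C=C(/C)CC/C=C(/C)CC[C@H]1C(C)C.COc1cc(C([O-])=O)ccc1O | intermediate
19 | (1R,2Z,6Z,10S)-3,7-dimethyl-10-(propan-2-yl)cyclodeca-2,6-dien-1-yl 4-hydroxy-3-methoxybenzoate | COc1cc(C(=O)O[C@H]2/C=C(/C)CC/C=C(/C)CC[C@H]2C(C)C)ccc1O | target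

**Summary**
Total step count: 8. Longest linear sequence: 8 steps (1 → 19); 4 and 17 are bought and enter at steps 2 and 8.

**Steps most likely to fail**

The enantioselective ring contraction of step 6 is the least certain step: deprotonation may occur at C2 instead of C13, [1,2]-shift may compete, and the enantiomeric excess may be low. The fallback uses known chemistry and sets out from 12. Treatment with n-BuLi in THF at −78 °C gives the racemic trans trienol F2. Esterification with (2S)-2-methoxy-2-phenylacetic acid (DCC, DMAP, CH2Cl2) gives two diastereomeric esters, the (1R,10S) ester F3 and the (1S,10R) ester F4, which are separated by chromatography; F4 is discarded. Reduction of F3 with LiAlH4 in Et2O at 0 °C releases the enantiopure alcohol, and the route is rejoined at 15.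

The Mitsunobu inversion of step 8 may be slow or give retention or elimination, because the carbinol is flanked by the isopropyl-bearing carbon and vanillic acid is only moderately acidic. The fallback sets out from 16 and sets C1 by reduction instead of substitution. Dess–Martin oxidation (NaHCO3, CH2Cl2) gives (2Z,6Z,10S)-3,7-dimethyl-10-(propan-2-yl)cyclodeca-2,6-dien-1-one F5. LiBH(s-Bu)3 in THF at −78 °C adds hydride to the carbonyl face away from the isopropyl group (1,2-addition, as the β-carbon is disubstituted) and gives the cis alcohol (1R,2Z,6Z,10S)-3,7-dimethyl-10-(propan-2-yl)cyclodeca-2,6-dien-1-ol F6. Acylation with commercial 4-acetoxy-3-methoxybenzoic acid (EDC·HCl, DMAP, CH2Cl2) gives the acetyl-protected ester F7, and pyrrolidine in CH2Cl2 at 0 °C removes the aryl acetate, arriving at 19.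

The dianion alkylation of step 2 may give low yield or mixed regiochemistry (attack through the internal carbon of the allyl anion, or allylic transposition on the chloride). The fallback sets out from 3 and builds the Z olefin from an acid dienolate instead. 3-Methylbut-2-enoic acid is converted into its dianion (LiN(i-Pr)2, 2 equiv, THF), transmetalated with CuI and alkylated at the γ-carbon by 3 to give (2Z,6Z)-3,7,11-trimethyldodeca-2,6,10-trienoic acid F1. LiAlH4 in Et2O at 0 °C reduces the acid, and the route is rejoined at 7.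

**Further compounds**
F1 | step 2 | (2Z,6Z)-3,7,11-trimethyldodeca-2,6,10-trienoic acid | OC(=O)/C=C(/C)CC/C=C(/C)CCC=C(C)C
F2 | step 6 | racemic trans-3,7-dimethyl-10-(prop-1-en-2-yl)cyclodeca-2Z,6Z-dien-1-ol, 1:1 mixture of (1R,10S) and (1S,10R) | O[C@@H]1/C=C(/C)CC/C=C(/C)CC[C@H]1C(C)=C.O[C@H]1/C=C(/C)CC/C=C(/C)CC[C@@H]1C(C)=C
F3 | step 6 | (1R,2Z,6Z,10S)-3,7-dimethyl-10-(prop-1-en-2-yl)cyclodeca-2,6-dien-1-yl (2S)-2-methoxy-2-phenylacetate | CO[C@H](C(=O)O[C@@H]1/C=C(/C)CC/C=C(/C)CC[C@H]1C(C)=C)c1ccccc1
F4 | step 6 | (1S,2Z,6Z,10R)-3,7-dimethyl-10-(prop-1-en-2-yl)cyclodeca-2,6-dien-1-yl (2S)-2-methoxy-2-phenylacetate | CO[C@H](C(=O)O[C@H]1/C=C(/C)CC/C=C(/C)CC[C@@H]1C(C)=C)c1ccccc1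
F5 | step 8 | (2Z,6Z,10S)-3,7-dimethyl-10-(propan-2-yl)cyclodeca-2,6-dien-1-one | O=C1/C=C(/C)CC/C=C(/C)CC[C@H]1C(C)C
F6 | step 8 | (1R,2Z,6Z,10S)-3,7-dimethyl-10-(propan-2-yl)cyclodeca-2,6-dien-1-ol | O[C@H]1/C=C(/C)CC/C=C(/C)CC[C@H]1C(C)C
F7 | step 8 | (1R,2Z,6Z,10S)-3,7-dimethyl-10-(propan-2-yl)cyclodeca-2,6-dien-1-yl 4-acetoxy-3-methoxybenzoate | COc1cc(C(=O)O[C@H]2/C=C(/C)CC/C=C(/C)CC[C@H]2C(C)C)ccc1OC(C)=O
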